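**The choice.** If the next run is to charge either 1.10 equiv of partner at 2 mol% of initiator (delta) or 0.280 equiv of partner at 8 mol% (gamma), the decision hangs on how far extra partner still pays.

| setting | teal | blue | red | delta | gamma |
|---|---|---|---|---|---|
| starting material | 0.51 M | 0.51 M | 0.51 M | 0.51 M | 0.51 M |
| partner | 0.21 equiv | 0.95 equiv | 1.1 equiv | 1.10 equiv | 0.280 equiv |
| protic impurity | 0.51 M | 0.51 M | 0.51 M | 0.510 M | 0.510 M |
| initiator | 2 mol% | 2 mol% | 4.6 mol% | 2 mol% | 8 mol% |
| remark | run made earlier | run made earlier | run made earlier |  |  |
| time |  |  |  | 10 min | 10 min |

| run | time / min | product / % | starting material / % |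
|---|---|---|---|
| teal | 0.667 | 2.7 | 27.2 |
| teal | 2.00 | 5.8 | 7.0 |
| teal | 3.00 | 7.2 | 3.2 |
| teal | 5.00 | 8.1 | 0.4 |
| blue | 0.417 | 4.1 | 37.0 |
| blue | 1.00 | 8.9 | 15.3 |
| blue | 2.00 | 11.3 | 4.1 |
| blue | 5.00 | 14.2 | 1.3 |
| red | 0.667 | 12.9 | 19.6 |
| red | 2.00 | 19.2 | 2.7 |
| red | 3.00 | 19.6 | 0 |
| red | 5.00 | 19.6 | 0.2 |

(standard deviation of a reading: 1 percentage point)

- the analysis behind the earlier runs scatters by 1 percentage point, standard deviation
- a reading or a percentage of product counts all its forms, free or not

- the flask that ends with the higher amount of product, in percent of the starting material charged, or "neither" when 2 percentage points or less lies between them (delta / gamma / neither)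
- final product, as a percentage of the starting material charged, in delta
- final product, as a percentage of the starting material charged, in gamma

**Mean partner.** Starting material is down to 0.4%, 1.3% and 0.2% in teal, blue and red at 5.00 min, so their last readings serve as final product. Partner falls during a run, so each run is placed at its mean partner: the average of the charge and what remains after product has taken its share, in percent of the starting material charged. That is 16.9% in teal and 87.9% in blue. Taking product as a saturating curve of mean partner, these two runs give a ceiling of 17.3% at 2 mol% and 19.3% as the half-yield partner, the mean partner at which product reaches half its ceiling, a half-saturation constant. Both are estimates carried through an assumed curve from two readings, each of which has a scatter of 1 percentage point. Holding this value, red makes the ceiling grow as initiator loading to the power 0.360, which puts gamma's ceiling at 28.5%.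

**The reckoning.** At the charged partner, delta stands at 14.7% and gamma at 16.9%, which favours gamma by 2.2 points. But gamma spends much of its partner, so its mean must be used: 14.4%, and on a second pass 14.8%. Delta, whose partner stays above the half-yield partner, reaches 14.5%. The gap of 0.30 points lies within the margin of 2 points, so this reckoning expects neither recipe to give more.

**The result.** The forecast, which differs slightly from this reckoning in its figures, gives 15.3% for delta, 14.5% for gamma and neither, noting of the initiator: “This is sublinear, as expected if the initiator is partly wasted.” The flask gives 15.3% for delta and 14.8% for gamma, so the answer is neither.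

    starting material + initiating radical → capped initiator + first chain carrier (k = 2.30 × 10⁶ /M/s)
    2 second chain carrier → ended chains A (k = 2.10 × 10⁷ /M/s)
    crystals ⇌ product, rate k3*(cs3 - [product]) while solid is left; crystals form when [product] > cs3 (solubility = 0.150 M, k = 8.30 /min)
    starting material + protic impurity → quenched substrate (k = 7.50 /M/min)
    2 first chain carrier → ended chains B (k = 5.40 × 10⁸ /M/s)
    starting material + second chain carrier → released group + first chain carrier (k = 13000 /M/s)
    initiator → 2 initiating radical (k = 0.0300 /min)
    partner + first chain carrier → product + second chain carrier (k = 31000 /M/s)

**Less partner.** Gamma ends with 47% of its partner, a mean of 20.6%, close to the half-yield partner. The neighbouring flask is gamma's recipe with 0.0700 equiv of partner. The 13% of partner it keeps gives a mean of 3.96%, and the same curve with gamma's ceiling gives 4.85%. The neighbouring flask ends at 6.07%.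

(All runs stem from a simulated flask with constants of no real substance; scatter was added.)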